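A direct plan would condense acetophenone A1 (2-OH free, 4-OMOM, 6-O-prenyl) with 2,2-dimethyl-8-prenylchromene-6-carbaldehyde to chalcone A2,
would close ring C by oxa-Michael addition to the racemic flavanone A3, and would then resolve C2, move the prenyl group from O5 to C8 and deprotect.
Its weakest operations would be three.
Ring C closure with resolution: the oxa-Michael addition is reversible and would give a racemate, so at least half of an advanced intermediate would be lost.
Prenyl transfer from O5 to C8 by a Claisen–Cope relay: it would have to prefer C8 to C6 at high temperature next to a labile C2 centre.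
Selective mono-protection and mono-alkylation of three phenols, and their release in acid beside two prenyl groups and a chromene: length without complexity.

**Strategy.** The route disconnects ring A at C4a–C5 instead of ring C at O1–C2, exploiting that ring A (oxygen at C5, C7 and C8a, the C4 acyl group at C4a) is a folded β-polycarbonyl chain. Ring C is made first, as an (S)-2-aryl-2,3-dihydropyran-4-one, by a catalytic asymmetric hetero-Diels–Alder reaction; its C6 (the future C8a) then receives a prenyl-bearing carbon attached to a dioxinone. In the key step heat unmasks an acylketene that acylates C4a and aromatises: ring A, both free phenols and the C8 prenyl group arise in one operation. C2 is set by a catalyst and never meets strong base, prenyl regiochemistry follows from connectivity, and no phenol is protected, so resolution, Claisen–Cope relay and protecting-group steps disappear.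

Key step: step 9

Abbreviations: Ar = 2,2-dimethyl-8-(3-methylbut-2-enyl)-2H-chromen-6-yl; prenyl = 3-methylbut-2-enyl.

Remark: the (S)-BINOL–titanium catalyst of step 4 is assumed to attack the Si face of the aldehyde, as it does in allylations; the centres other than C2 in 13 to 16 form as mixtures and are erased on aromatisation.

**Step 1**
Reactants: 1 3-bromo-4-hydroxybenzaldehyde
Product: 2 3-bromo-4-(2-methylbut-3-yn-2-yloxy)benzaldehyde
Conditions: 3-chloro-3-methylbut-1-yne, DBU, CuCl2·2H2O (1 mol %), MeCN, 0 °C to rt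
Reagents that add atoms: 3-chloro-3-methylbut-1-yne, CC(C)(Cl)C#C
Why: Copper-catalysed O-propargylation of a phenol with a tertiary propargylic chloride, which suits this acidic, electron-poor phenol and runs far below the onset of the Claisen rearrangement.

**Step 2**
Reactants: 2 3-bromo-4-(2-methylbut-3-yn-2-yloxy)benzaldehyde
Product: 5 8-bromo-2,2-dimethyl-2H-chromene-6-carbaldehyde, via allenylphenol 3 (not isolated), via o-quinone methide 4 (not isolated)
Conditions: PhNEt2, 190 °C
Reagents that add atoms: none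
Why: Aromatic propargyl Claisen rearrangement to the only free ortho carbon (the other carries bromine) gives allenylphenol 3 after enolisation, a 1,5-hydrogen shift gives the Z o-quinone methide 4, and an oxa-6π electrocyclisation closes ring D without creating a stereocentre.

**Step 3**
Reactants: 5 8-bromo-2,2-dimethyl-2H-chromene-6-carbaldehyde
Product: 6 2,2-dimethyl-8-(3-methylbut-2-enyl)-2H-chromene-6-carbaldehyde
Conditions: tributyl(3-methylbut-2-enyl)stannane, Pd(PPh3)4 (5 mol %), DMF, 100 °C
Reagents that add atoms: tributyl(3-methylbut-2-enyl)stannane, CCCC[Sn](CCCC)(CCCC)CC=C(C)C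
Why: Migita–Kosugi–Stille coupling, in which oxidative addition of the aryl bromide to zerovalent palladium, transmetalation and reductive elimination at the unsubstituted allyl terminus should give the linear prenyl group, with the aldehyde and the chromene alkene as spectators.

**Step 4**
Reactants: 6 2,2-dimethyl-8-(3-methylbut-2-enyl)-2H-chromene-6-carbaldehyde; 7 (E)-1-methoxy-3-(trimethylsilyloxy)buta-1,3-diene (Danishefsky's diene)
Product: 9 (2S)-2-Ar-2,3-dihydro-4H-pyran-4-one, via aldol silyl ether 8 (not isolated)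
Conditions: (S)-BINOL (20 mol %), Ti(OiPr)4 (10 mol %), 4 Å MS, Et2O, −20 °C; then TFA, CH2Cl2, 0 °C
Reagents that add atoms: none
Why: BINOL–titanium-catalysed asymmetric hetero-Diels–Alder reaction in its Mukaiyama aldol–cyclisation form, in which the catalyst should lead the diene terminus to the Si face of the aldehyde to give 8 and TFA then closes the ring by oxa-Michael addition and loss of methanol, so that C2 is set as S by the catalyst.

**Step 5**
Reactants: 10 2,2,6-trimethyl-4H-1,3-dioxin-4-one
Product: 11 2,2-dimethyl-6-(4-methylpent-3-enyl)-4H-1,3-dioxin-4-one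
Conditions: LiN(i-Pr)2, THF/DMPU, −78 °C; prenyl bromide, −78 to −20 °C
Reagents that add atoms: prenyl bromide, CC(C)=CCBr
Why: γ-Alkylation of the lithium dienolate of the dioxinone (vinylogous enolate alkylation), in which the polar cosolvent favours attack of the exocyclic carbon on the primary allylic bromide in the SN2 sense.

**Step 6**
Reactants: 11 2,2-dimethyl-6-(4-methylpent-3-enyl)-4H-1,3-dioxin-4-one
Product: 12 tert-butyl{[2,2-dimethyl-6-(4-methylpent-3-enylidene)-6H-1,3-dioxin-4-yl]oxy}dimethylsilane (alkylidene E/Z mixture)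
Conditions: LiN(i-Pr)2, THF, −78 °C; TBSCl, DMPU, −78 to 0 °C
Reagents that add atoms: tert-butyldimethylsilyl chloride, CC(C)(C)[Si](C)(C)Cl
Why: O-Silylation of the lithium dienolate (silyl ketene acetal formation) gives the cross-conjugated silyl dienol ether, whose alkylidene geometry is of no consequence.

**Step 7**
Reactants: 9 (2S)-2-Ar-2,3-dihydro-4H-pyran-4-one; 12 silyl dienol ether
Product: 13 (2S)-2-Ar-4-(tert-butyldimethylsilyloxy)-6-[1-(2,2-dimethyl-4-oxo-4H-1,3-dioxin-6-yl)-4-methylpent-3-enyl]-3,6-dihydro-2H-pyran (mixture at C6 and at the side-chain carbon)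
Conditions: 12 (1.5 equiv), TBSOTf (0.3 equiv), 2,6-di-tert-butylpyridine (0.1 equiv), CH2Cl2, −78 °C; Et3N quench
Reagents that add atoms: none
Why: Vinylogous Mukaiyama–Michael addition, in which silylation of the vinylogous ester carbonyl gives a 4-silyloxy oxocarbenium ion that is attacked at C6 by the γ-carbon of 12, silyl transfer regenerates TBSOTf and fixes the enol ether at C4=C5, and the new centres at C6 (2,6-trans expected from axial attack) and in the side chain need no control because both are erased later.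

**Step 8**
Reactants: 13 silyl enol ether
Product: 14 (2S)-2-Ar-6-[1-(2,2-dimethyl-4-oxo-4H-1,3-dioxin-6-yl)-4-methylpent-3-enyl]-2,3-dihydro-4H-pyran-4-one (both side-chain epimers)
Conditions: Pd(OAc)2 (1.2 equiv), MeCN, rt
Reagents that add atoms: none
Why: Saegusa–Ito oxidation, in which the silyl enol ether passes to a palladium enolate at C5 and β-hydride elimination of the C6 hydrogen restores the vinylogous ester with the side chain now on C6, the site being fixed by the position of the enol ether and C2 left untouched.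

**Step 9**
Reactants: 14 pyranone–dioxinone
Product: 17 maackiaflavanone B, via acylketene 15 (not isolated), via dienone 16 (not isolated)
Conditions: toluene (0.003 M, slow addition), 110 °C, Ar
Reagents that add atoms: none
Why: Proposed new method: thermal retro-(4+2) cleavage of the dioxinone expels acetone and gives acylketene 15, whose ketene carbon (the future C5) is attacked by the pyranone α-carbon (the future C4a), the nucleophilic carbon of the vinylogous ester, or, seen from the C7 enol, closes by 6π electrocyclisation of a dienylketene; the resulting dienone 16 tautomerises to the phloroglucinol ring. The closest known reactions are the Claisen-type folding of 3,5,7-triketo esters to acylphloroglucinols, the dienylketene electrocyclisation that ends the Danheiser benzannulation, and the use of dioxinones as acylketene sources in resorcylate synthesis. Ring A is closed by the C4a–C5 bond in a 6-(enolendo)-exo-dig mode (disrotatory if seen as the 6π closure), and no other ring is formed. No lasting stereocentre is created: the side-chain centre and C4a of 16 become sp2 on aromatisation, and C2, set in step 4, is a spectator because the medium holds neither base nor acid to open ring C. The step needs C-acylation at C4a in preference to O-acylation, to aldol-type folding and to intermolecular capture of the ketene: O1 is already an ether so no 2-pyranone can form, the C4 carbonyl lies trans to the chain across the C4a=C8a bond so the aldol mode is out of reach, the prenyl group sits on the carbon next to C8a so only the 8-prenyl isomer can arise, and high dilution keeps the free phenols of the product away from the ketene.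

**Compound list**

1 | 3-bromo-4-hydroxybenzaldehyde | O=Cc1ccc(O)c(Br)c1 | starting material
2 | 3-bromo-4-(2-methylbut-3-yn-2-yloxy)benzaldehyde | O=Cc1ccc(OC(C)(C)C#C)c(Br)c1 | intermediate
3 | allenylphenol: 3-bromo-4-hydroxy-5-(3-methylbuta-1,2-dienyl)benzaldehyde, not isolated | O=Cc1cc(Br)c(O)c(C=C=C(C)C)c1 | intermediate
4 | o-quinone methide: 5-bromo-3-[(Z)-3-methylbut-2-enylidene]-4-oxocyclohexa-1,5-diene-1-carbaldehyde, not isolated | O=CC1=C/C(=C/C=C(C)C)C(=O)C(Br)=C1 | intermediate
5 | 8-bromo-2,2-dimethyl-2H-chromene-6-carbaldehyde | O=Cc1cc(Br)c2OC(C)(C)C=Cc2c1 | intermediate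
6 | 2,2-dimethyl-8-(3-methylbut-2-enyl)-2H-chromene-6-carbaldehyde | O=Cc1cc(CC=C(C)C)c2OC(C)(C)C=Cc2c1 | intermediate
7 | (E)-1-methoxy-3-(trimethylsilyloxy)buta-1,3-diene | CO/C=C/C(=C)O[Si](C)(C)C | starting material
8 | aldol silyl ether: (1E,5S)-5-Ar-1-methoxy-5-(trimethylsilyloxy)pent-1-en-3-one, not isolated | CO/C=C/C(=O)C[C@H](O[Si](C)(C)C)c1cc(CC=C(C)C)c2OC(C)(C)C=Cc2c1 | intermediate
9 | (2S)-2-Ar-2,3-dihydro-4H-pyran-4-one | O=C1C=CO[C@@H](C1)c1cc(CC=C(C)C)c2OC(C)(C)C=Cc2c1 | intermediate
10 | 2,2,6-trimethyl-4H-1,3-dioxin-4-one | CC1=CC(=O)OC(C)(C)O1 | starting material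
11 | 2,2-dimethyl-6-(4-methylpent-3-enyl)-4H-1,3-dioxin-4-one | CC(C)=CCCC1=CC(=O)OC(C)(C)O1 | intermediate
12 | tert-butyl{[2,2-dimethyl-6-(4-methylpent-3-enylidene)-6H-1,3-dioxin-4-yl]oxy}dimethylsilane | CC(C)=CCC=C1C=C(O[Si](C)(C)C(C)(C)C)OC(C)(C)O1 | intermediate
13 | (2S)-2-Ar-4-(tert-butyldimethylsilyloxy)-6-[1-(2,2-dimethyl-4-oxo-4H-1,3-dioxin-6-yl)-4-methylpent-3-enyl]-3,6-dihydro-2H-pyran (mixture at C6 and side-chain carbon) | CC(C)=CCC(C1C=C(O[Si](C)(C)C(C)(C)C)C[C@@H](c2cc(CC=C(C)C)c3OC(C)(C)C=Cc3c2)O1)C1=CC(=O)OC(C)(C)O1 | intermediate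
14 | (2S)-2-Ar-6-[1-(2,2-dimethyl-4-oxo-4H-1,3-dioxin-6-yl)-4-methylpent-3-enyl]-2,3-dihydro-4H-pyran-4-one (both side-chain epimers) | CC(C)=CCC(C1=CC(=O)C[C@@H](c2cc(CC=C(C)C)c3OC(C)(C)C=Cc3c2)O1)C1=CC(=O)OC(C)(C)O1 | intermediate
15 | acylketene: 4-[(2S)-2-Ar-4-oxo-3,4-dihydro-2H-pyran-6-yl]-7-methyl-3-oxoocta-1,6-dien-1-one, not isolated | CC(C)=CCC(C(=O)C=C=O)C1=CC(=O)C[C@@H](c2cc(CC=C(C)C)c3OC(C)(C)C=Cc3c2)O1 | intermediate
16 | dienone: (2S)-2-Ar-7-hydroxy-8-prenyl-2,3-dihydro-4H-chromene-4,5(4aH)-dione (4a-H tautomer of 17), not isolated | CC(C)=CCC1=C2O[C@H](c3cc(CC=C(C)C)c4OC(C)(C)C=Cc4c3)CC(=O)C2C(=O)C=C1O | intermediate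
17 | maackiaflavanone B, (2S)-5,7-dihydroxy-2-(2,2-dimethyl-8-prenyl-2H-chromen-6-yl)-8-prenylchroman-4-one | CC(C)=CCc1cc([C@@H]2CC(=O)c3c(O)cc(O)c(CC=C(C)C)c3O2)cc2c1OC(C)(C)C=C2 | target

**Step count and risks**

Total step count: 9. Longest linear sequence: 7 (steps 1, 2, 3, 4, 7, 8, 9).

Step 9 (key step). The ketene may be lost to dimerisation, to (4+2) or ene reactions with the neighbouring prenyl alkene, or to attack by the ring oxygen followed by ionisation at C2, before C4a can react. The fallback uses known chemistry only and gives up the late construction of ring A; it sets out from aldehyde 6 and returns to the route at 17. 2,4,6-Trihydroxyacetophenone would be C-prenylated (prenyl bromide, DBU) to 1-(2,4,6-trihydroxy-3-prenylphenyl)ethanone F1. Protection (MOMCl, i-Pr2NEt) would give the 4,6-bis(methoxymethyl) ether F2, whose free 2-hydroxyl lies next to the prenyl group, and C-acylation (LiN(SiMe3)2, Boc2O) the tert-butyl β-keto ester F3. Knoevenagel condensation of F3 with 6 (piperidine, AcOH) would give the alkylidene β-keto ester F4. A cinchona-derived bifunctional thiourea would close ring C by enantioselective oxa-Michael addition to the (2S)-flavanone-3-carboxylate F5. TsOH in warm toluene would remove the ester with decarboxylation to the bis-MOM flavanone F6, and dilute HCl in MeOH would then give 17.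

Step 7. The hindered γ-carbon of 12 may react too slowly or through its α-carbon, and the oxocarbenium ion may ionise at the benzylic C2–O bond and erode the configuration. The fallback makes the same compound by Claisen-type chain assembly and closes ring C afterwards; it sets out from 6 and 11 and returns at 14. Nagao acetate aldol of 6 with commercial (R)-3-acetyl-4-isopropyl-1,3-thiazolidine-2-thione (Sn(OTf)2, N-ethylpiperidine) would give the (S)-carbinol thioimide F7 through the chelated chair transition state. Aminolysis (MeNHOMe·HCl, imidazole) would give the Weinreb amide F8, and TBSCl with imidazole the silyl ether F9. γ-Acetylation of the lithium dienolate of 11 (LiN(SiMe3)2, AcCl) would give the keto-dioxinone F10, whose dianion (LiN(i-Pr)2) would be acylated at the methyl terminus by F9 to the diketo-dioxinone F11. HF·pyridine would free the alcohol to the hydroxy diketone F12, and catalytic TsOH would close ring C by hemiketal formation and dehydration to 14.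

Step 3. Transfer of the prenyl group with allylic transposition would give the 1,1-dimethylallyl isomer, which is hard to separate. The fallback builds the prenyl group on the ring in two stages; it sets out from 5 and returns at 6. Stille coupling of 5 with allyltributylstannane (Pd(PPh3)4), where both allyl termini are alike, would give 8-allyl-2,2-dimethyl-2H-chromene-6-carbaldehyde F13. Cross-metathesis with 2-methylbut-2-ene (second-generation Grubbs catalyst) would then give 6, the hindered chromene alkene being expected to stay out of the metathesis.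

**Further compounds**

F1 | step 9 | 1-[2,4,6-trihydroxy-3-(3-methylbut-2-enyl)phenyl]ethanone | CC(=O)c1c(O)cc(O)c(CC=C(C)C)c1O
F2 | step 9 | 1-[2-hydroxy-4,6-bis(methoxymethoxy)-3-(3-methylbut-2-enyl)phenyl]ethanone | CC(=O)c1c(O)c(CC=C(C)C)c(OCOC)cc1OCOC
F3 | step 9 | tert-butyl 3-[2-hydroxy-4,6-bis(methoxymethoxy)-3-(3-methylbut-2-enyl)phenyl]-3-oxopropanoate | CC(C)(C)OC(=O)CC(=O)c1c(O)c(CC=C(C)C)c(OCOC)cc1OCOC
F4 | step 9 | tert-butyl 3-Ar-2-[2-hydroxy-4,6-bis(methoxymethoxy)-3-prenylbenzoyl]prop-2-enoate | CC(C)(C)OC(=O)C(=Cc1cc(CC=C(C)C)c2OC(C)(C)C=Cc2c1)C(=O)c1c(O)c(CC=C(C)C)c(OCOC)cc1OCOC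
F5 | step 9 | tert-butyl (2S)-2-Ar-5,7-bis(methoxymethoxy)-4-oxo-8-prenylchromane-3-carboxylate | CC(C)(C)OC(=O)C1C(=O)c2c(OCOC)cc(OCOC)c(CC=C(C)C)c2O[C@@H]1c1cc(CC=C(C)C)c3OC(C)(C)C=Cc3c1
F6 | step 9 | (2S)-2-Ar-5,7-bis(methoxymethoxy)-8-prenylchroman-4-one | O=C1C[C@@H](c2cc(CC=C(C)C)c3OC(C)(C)C=Cc3c2)Oc2c(CC=C(C)C)c(OCOC)cc(OCOC)c21
F7 | step 7 | (4R)-3-[(3S)-3-Ar-3-hydroxypropanoyl]-4-isopropyl-1,3-thiazolidine-2-thione | O=C(C[C@H](O)c1cc(CC=C(C)C)c2OC(C)(C)C=Cc2c1)N1[C@H](C(C)C)CSC1=S
F8 | step 7 | (3S)-3-Ar-3-hydroxy-N-methoxy-N-methylpropanamide | CON(C)C(=O)C[C@H](O)c1cc(CC=C(C)C)c2OC(C)(C)C=Cc2c1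
F9 | step 7 | (3S)-3-Ar-3-(tert-butyldimethylsilyloxy)-N-methoxy-N-methylpropanamide | CON(C)C(=O)C[C@H](O[Si](C)(C)C(C)(C)C)c1cc(CC=C(C)C)c2OC(C)(C)C=Cc2c1
F10 | step 7 | 2,2-dimethyl-6-(6-methyl-2-oxohept-5-en-3-yl)-4H-1,3-dioxin-4-one | CC(=O)C(CC=C(C)C)C1=CC(=O)OC(C)(C)O1
F11 | step 7 | 6-[(10S)-10-Ar-10-(tert-butyldimethylsilyloxy)-2-methyl-6,8-dioxodec-2-en-5-yl]-2,2-dimethyl-4H-1,3-dioxin-4-one | CC(C)=CCC(C(=O)CC(=O)C[C@H](O[Si](C)(C)C(C)(C)C)c1cc(CC=C(C)C)c2OC(C)(C)C=Cc2c1)C1=CC(=O)OC(C)(C)O1
F12 | step 7 | 6-[(10S)-10-Ar-10-hydroxy-2-methyl-6,8-dioxodec-2-en-5-yl]-2,2-dimethyl-4H-1,3-dioxin-4-one | CC(C)=CCC(C(=O)CC(=O)C[C@H](O)c1cc(CC=C(C)C)c2OC(C)(C)C=Cc2c1)C1=CC(=O)OC(C)(C)O1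
F13 | step 3 | 8-allyl-2,2-dimethyl-2H-chromene-6-carbaldehyde | O=Cc1cc(CC=C)c2OC(C)(C)C=Cc2c1
A1 | direct plan | 1-[2-hydroxy-4-(methoxymethoxy)-6-(3-methylbut-2-enyloxy)phenyl]ethanone | CC(=O)c1c(O)cc(OCOC)cc1OCC=C(C)C
A2 | direct plan | (E)-3-Ar-1-[2-hydroxy-4-(methoxymethoxy)-6-(3-methylbut-2-enyloxy)phenyl]prop-2-en-1-one | O=C(/C=C/c1cc(CC=C(C)C)c2OC(C)(C)C=Cc2c1)c1c(O)cc(OCOC)cc1OCC=C(C)C
A3 | direct plan | racemic 2-Ar-7-(methoxymethoxy)-5-(3-methylbut-2-enyloxy)chroman-4-one | O=C1CC(c2cc(CC=C(C)C)c3OC(C)(C)C=Cc3c2)Oc2cc(OCOC)cc(OCC=C(C)C)c21
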